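Retrosynthetic cuts, in order: the exocyclic C11=C13 bond (back to a C13 silyloxymethyl group); C2–C3 (to a C2 aldehyde and a (Z)-propenyl metal); the C5–O acyl bond; C9–O/C10–H (to a C9=C10 alkene) and C1–O (to a C1=C10 alkene); finally the ring bonds C9–C10 and C1–C5, with C5–C9 restored, to a cyclopentanone enamine and methyl but-2-ynoate.
Feature used: C10 (with its methyl C14) and C1 (with carbonyl carbon C2) are neighbouring ring atoms that map onto the two sp carbons of a but-2-ynoate. The other five ring carbons C5–C9, with the cis γ-lactone across C6/C7, are a commercial bicyclic cyclopentene lactone, so the seven-membered ring is that cyclopentane with two alkyne carbons inserted into its C5–C9 bond.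
Forward order: the lactone ring is bought; C13 is attached and masked; the cyclopentane is oxidised at C5 and made into an enamine; (2+2) addition and cyclobutene opening give the cycloheptadiene; C5, C1 and C9/C10 are then adjusted, C2 is taken from ester to Z-enone, and the methylene lactone is released last.
Stereochemistry: C6 and C7 are those of the starting lactone. Hydride attack on the convex face gives 5α-OH, which directs the epoxide and hence the 1α-oxygen. Borane adds to the open β face (9β-OH, 10α-CH3). C5 is inverted by oxidation and 1α-hydroxyl-directed reduction. The Z olefin comes from (Z)-1-bromoprop-1-ene with retention.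

Key step: step 7

Conventions: target numbering is used for every compound (C12 = lactone C=O, C13 = carbon on C11, C14 = methyl on C10). β is the face of the carbocycle carrying H-6 and H-7, α the face carrying the C6–O and C7–C11 bonds; exo on C11 means cis to H-7. TBDPS = tert-butyldiphenylsilyl, TES = triethylsilyl.
Assumption: intermediate 18 is drawn in its simplest form (one C–B bond, hydroxyls written free), and 28 is carried as both C2 epimers.

Step 1
Reactants: 1 (1S,5R)-2-oxabicyclo[3.3.0]oct-6-en-3-one; 2 formaldehyde
Product: 4 11-exo-(hydroxymethyl) lactone, via lithium enolate 3 (not isolated)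
Conditions: LiN(iPr)2 (1.1 equiv), THF, −78 °C; CH2O gas (cracked paraformaldehyde), −78 → −20 °C; H2O quench
Reagents that add atoms: none
Why: Aldol-type hydroxymethylation of the lactone enolate, which is attacked on the convex face of the cis-fused bicycle so that CH2OH lies cis to H-7 (a temporary centre that is erased in step 21), installs C13 at the only stage where the lactone is the sole enolisable group.

Step 2
Reactants: 4 11-exo-(hydroxymethyl) lactone
Product: 5 13-O-TBDPS ether
Conditions: TBDPSCl, imidazole, DMF, 0 °C → rt
Reagents that add atoms: tert-butyl(chloro)diphenylsilane, CC(C)(C)[Si](Cl)(c1ccccc1)c1ccccc1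
Why: Standard silylation of a primary alcohol; the TBDPS ether is chosen because it withstands the aqueous acid of step 8, the acid of step 11 and all oxidants, and keeps the β-oxygenated lactone from eliminating until the end.

Step 3
Reactants: 5 13-O-TBDPS ether
Product: 6 5β-hydroxy alkene
Conditions: SeO2 (1.2 equiv), 1,4-dioxane, 90 °C
Reagents that add atoms: selenium dioxide, O=[Se]=O
Why: Riley allylic oxidation: the ene reaction followed by a [2,3]-sigmatropic shift returns the double bond to C8=C9 and oxidises the ring CH2 (C5) in preference to the ring-fusion CH (C7), selenium engaging the convex face so that the new hydroxyl is β (this centre is removed in step 5).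

Step 4
Reactants: 6 5β-hydroxy alkene
Product: 7 5β-hydroxy saturated lactone
Conditions: H2 (1 atm), 5% Pd/C, EtOAc, rt
Reagents that add atoms: none
Why: Heterogeneous hydrogenation of a disubstituted alkene; no stereocentre is formed, and a neutral solvent at ambient pressure limits hydrogenolysis of the allylic C5–O bond.

Step 5
Reactants: 7 5β-hydroxy saturated lactone
Product: 8 5-oxo lactone
Conditions: Dess–Martin periodinane, NaHCO3, CH2Cl2, rt
Reagents that add atoms: none
Why: Dess–Martin oxidation of a secondary alcohol under buffered conditions gives the α-acyloxy cyclopentanone, whose C6 centre cannot epimerise because a trans-fused bicyclo[3.3.0] lactone is too strained.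

Step 6
Reactants: 8 5-oxo lactone; 9 pyrrolidine
Product: 10 pyrrolidine enamine (N on C5, C5=C9)
Conditions: pyrrolidine (1.5 equiv), 4 Å molecular sieves, toluene, rt; then evaporation of excess amine
Reagents that add atoms: none
Why: Enamine condensation, which puts the double bond toward the CH2 (C9) because the alternative C5=C6 enamine would lie at the ring fusion and carry the acyloxy group, while ambient temperature and sieves keep pyrrolidine from opening the lactone.

Step 7
Reactants: 10 pyrrolidine enamine; 11 methyl but-2-ynoate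
Product: 13 lactone-fused aminocycloheptadiene ester, via aminocyclobutene 12 (not isolated)
Conditions: methyl but-2-ynoate (2 equiv), toluene (1 M), 90 °C, sealed tube
Reagents that add atoms: none
Why: The enamine carbon C9 adds in conjugate fashion to the methyl-bearing alkyne carbon (C10), the allenolate carbon C1 closes on the iminium carbon C5 (4-exo-trig) to give the cis-fused aminocyclobutene 12, and the donor nitrogen and acceptor ester across the strained ring then drive cleavage of the old C5–C9 bond in a four-electron, largely zwitterionic opening that leaves C5=C1 and C10=C9 in a seven-membered ring. The closest known reaction type is the (2+2) addition of cyclic ketone enamines to acetylenic esters with two-carbon ring enlargement, run here hot and concentrated because a but-2-ynoate is a weaker acceptor than a propiolate or an acetylenedicarboxylate. Only the four-membered ring is made by bond closure; the cycloheptadiene arises from it by cleavage of the shared bond, not by a second closure. No stereocentre is created, since the two centres of 12 return to sp2, and C6, C7 and C11 are untouched. The step needs one orientation of the alkyne and one enamine regioisomer: the β-carbon of the ynoate is the electrophilic one, so C9 bonds to the methyl-bearing carbon, and the enamine double bond lies toward C9 for the reason given in step 6. An aprotic medium is used so that the zwitterion closes to 12 instead of being protonated to an open-chain adduct.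

Step 8
Reactants: 13 lactone-fused aminocycloheptadiene ester
Product: 14 conjugated keto ester
Conditions: 1 M aq. HCl, THF, rt
Reagents that add atoms: water, O
Why: Acid hydrolysis of a vinylogous carbamate: protonation at the diene terminus C9 gives a conjugated iminium ion that releases pyrrolidine and the alkylidene β-keto ester with the double bond at C1=C10, the β,γ-isomer converging to it through the dienol, and no stereocentre is formed.

Step 9
Reactants: 14 conjugated keto ester
Product: 15 5α-hydroxy enoate
Conditions: NaBH4, CeCl3·7H2O, MeOH, −78 °C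
Reagents that add atoms: none
Why: Luche reduction gives 1,2-addition to the enone carbonyl without conjugate reduction or lactone attack, hydride arriving on the convex β face, anti to the neighbouring C6–O bond, so that the new hydroxyl is 5α, cis to the lactone oxygen.

Step 10
Reactants: 15 5α-hydroxy enoate
Product: 16 1α,10α-epoxy-5α-hydroxy ester
Conditions: VO(acac)2 (5 mol%), t-BuOOH (in decane), toluene, 40 °C
Reagents that add atoms: tert-butyl hydroperoxide, CC(C)(C)OO
Why: Vanadium-catalysed hydroxyl-directed epoxidation of an allylic alcohol: the alkylperoxide held on vanadium by the C5 oxygen is delivered to the same face of the tetrasubstituted C1=C10 bond, which sets the 1α,10α-epoxide (cis delivery is dependable in cycloheptenols), gentle warming making up for the ester-deactivated alkene.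

Step 11
Reactants: 16 1α,10α-epoxy-5α-hydroxy ester
Product: 17 1α,5α-dihydroxy-9(10)-ene ester
Conditions: camphorsulfonic acid (10 mol%), toluene, 60 °C
Reagents that add atoms: none
Why: Acid-catalysed isomerisation of a β,β-disubstituted glycidic ester to the α-hydroxy β,γ-unsaturated ester: the tertiary C10–O bond ionises while the ester keeps the C1–O bond intact (so C1 stays α-oxygenated), and loss of H-9 gives the more substituted ring alkene under equilibrating conditions.

Step 12
Reactants: 17 1α,5α-dihydroxy-9(10)-ene ester
Product: 19 tetraol, via 9β-boranyl triol 18 (not isolated)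
Conditions: BH3·THF (6 equiv), NaBH4 (10 mol%), THF, 0 °C → rt; then 30% H2O2, aq. NaOAc, 0 °C → rt
Reagents that add atoms: hydrogen peroxide, OO
Why: Hydroboration–oxidation combined with the hydroxyl-assisted borane/NaBH4 reduction of an α-hydroxy ester (the lactone has no neighbouring hydroxyl and is spared): boron adds to the less substituted C9 and hydrogen to C10, syn and on the β face, away from the cyclic borate that bridges the 1α,5α-diol and away from the lactone, and oxidation with retention gives 9β-OH and 10α-CH3.

Step 13
Reactants: 19 tetraol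
Product: 20 2,9-bis-O-TES ether
Conditions: TESCl (2.2 equiv), imidazole, DMF, −20 → 0 °C
Reagents that add atoms: chlorotriethylsilane, CC[Si](Cl)(CC)CC
Why: Kinetic silylation that takes the primary C2 hydroxyl and the unencumbered C9 hydroxyl, while the C5 hydroxyl, wedged between the quaternary C1 and the acyloxy-bearing C6, and the tertiary C1 hydroxyl are left free.

Step 14
Reactants: 20 2,9-bis-O-TES ether
Product: 21 5-oxo-1α-hydroxy bis-TES ether
Conditions: Dess–Martin periodinane, NaHCO3, CH2Cl2, 0 °C → rt
Reagents that add atoms: none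
Why: Dess–Martin oxidation of the only free secondary alcohol gives the α-hydroxy ketone under buffered, non-basic conditions that avoid α-ketol rearrangement and silyl loss.

Step 15
Reactants: 21 5-oxo-1α-hydroxy bis-TES ether
Product: 22 1α,5β-dihydroxy bis-TES ether
Conditions: Me4NBH(OAc)3 (5 equiv), MeCN/AcOH (10:1), −30 °C
Reagents that add atoms: none
Why: Evans–Saksena hydroxyl-directed reduction: the tertiary 1α-hydroxyl exchanges onto boron and delivers hydride to C5 from the α face, so the new hydroxyl is 5β, trans to the C1 hydroxyl and to the C6 oxygen.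

Step 16
Reactants: 22 1α,5β-dihydroxy bis-TES ether; 23 3-methylbutanoic anhydride
Product: 24 5β-isovalerate
Conditions: 3-methylbutanoic anhydride (3 equiv), DMAP (0.2 equiv), Et3N, CH2Cl2, rt
Reagents that add atoms: none
Why: DMAP-catalysed acylation of the single secondary hydroxyl with retention at C5; the tertiary C1 hydroxyl does not acylate under these conditions.

Step 17
Reactants: 24 5β-isovalerate
Product: 26 1β-carbaldehyde, via primary alcohol 25 (not isolated)
Conditions: (COCl)2, DMSO, CH2Cl2, −78 → −40 °C; then Et3N, −78 → 0 °C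
Reagents that add atoms: none
Why: Swern oxidation applied directly to a silyl ether: the primary triethylsilyl ether is cleaved by the chlorosulfonium medium and oxidised to the aldehyde while the secondary C9 triethylsilyl ether and the TBDPS ether persist, and the aldehyde cannot enolise because C1 is quaternary.

Step 18
Reactants: 26 1β-carbaldehyde; 27 (Z)-1-bromoprop-1-ene
Product: 28 (Z)-allylic alcohol (both C2 epimers)
Conditions: CrCl2 (6 equiv), NiCl2 (2 mol%), DMF, rt
Reagents that add atoms: none
Why: Nozaki–Hiyama–Kishi addition: the alkenylchromium species, formed with retention of the Z geometry, adds only to the aldehyde in the presence of lactone, isovalerate and free tertiary hydroxyl, and the new C2 carbinol centre (formed without control) is removed in step 19.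

Step 19
Reactants: 28 (Z)-allylic alcohol
Product: 29 silylated Z-enone
Conditions: Dess–Martin periodinane, NaHCO3, CH2Cl2, 0 °C
Reagents that add atoms: none
Why: Dess–Martin oxidation of the allylic alcohol under neutral buffered conditions gives the α-hydroxy Z-enone without isomerising the cis double bond.

Step 20
Reactants: 29 silylated Z-enone
Product: 30 9β,13-dihydroxy Z-enone
Conditions: HF·pyridine, pyridine, THF, 0 °C → rt
Reagents that add atoms: none
Why: Fluoride-mediated desilylation under buffered acidic conditions removes the C9 triethylsilyl and C13 TBDPS groups without base, so the isovalerate does not migrate and the Z-enone and the β-hydroxymethyl lactone survive.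

Step 21
Reactants: 30 9β,13-dihydroxy Z-enone
Product: 32 CNP0186412.2 (target), via 13-mesylate 31 (not isolated)
Conditions: MsCl (1.1 equiv), Et3N (5 equiv), CH2Cl2, −20 °C → rt
Reagents that add atoms: none
Why: Selective sulfonylation of the primary alcohol followed by E1cB elimination of the β-mesyloxy lactone forms the exocyclic C11=C13 bond and erases the temporary C11 centre, the secondary C9 and tertiary C1 hydroxyls being too hindered to react at low temperature.

Compound list
1 | (1S,5R)-2-oxabicyclo[3.3.0]oct-6-en-3-one (cis-fused; C8=C9, C5 = ring CH2 next to C6) | O=C1O[C@@H]2[C@H](C1)C=CC2 | starting material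
2 | formaldehyde (monomer, cracked from paraformaldehyde) | C=O | starting material
3 | lithium enolate of 1 (C11=C12–OLi; not isolated) | [Li+].[O-]C1=C[C@@H]2C=CC[C@@H]2O1 | intermediate
4 | 11-exo-(hydroxymethyl) lactone (1 with CH2OH on C11, cis to H-7) | O=C1O[C@@H]2[C@H]([C@@H]1CO)C=CC2 | intermediate
5 | 13-O-TBDPS ether of 4 | O=C1O[C@@H]2[C@H]([C@@H]1CO[Si](c3ccccc3)(c4ccccc4)C(C)(C)C)C=CC2 | intermediate
6 | 5β-hydroxy alkene (5 with OH on C5 trans to the lactone oxygen; C8=C9 kept) | O=C1O[C@@H]2[C@H]([C@@H]1CO[Si](c3ccccc3)(c4ccccc4)C(C)(C)C)C=C[C@H]2O | intermediate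
7 | 5β-hydroxy saturated lactone (8,9-dihydro-6) | O=C1O[C@@H]2[C@H]([C@@H]1CO[Si](c3ccccc3)(c4ccccc4)C(C)(C)C)CC[C@H]2O | intermediate
8 | 5-oxo lactone (cis-fused keto lactone with 11-exo-CH2OTBDPS) | O=C1O[C@@H]2[C@H]([C@@H]1CO[Si](c3ccccc3)(c4ccccc4)C(C)(C)C)CCC2=O | intermediate
9 | pyrrolidine | C1CCNC1 | starting material
10 | pyrrolidine enamine of 8 (pyrrolidin-1-yl on C5, C5=C9) | O=C1O[C@@H]2[C@H]([C@@H]1CO[Si](c3ccccc3)(c4ccccc4)C(C)(C)C)CC=C2N5CCCC5 | intermediate
11 | methyl but-2-ynoate | CC#CC(=O)OC | starting material
12 | aminocyclobutene (cyclobutene C5–C9–C10(CH3)=C1(CO2CH3) cis-fused on the β face; pyrrolidin-1-yl α on C5, H-9 α; not isolated) | O=C1O[C@@H]2[C@H]([C@@H]1CO[Si](c3ccccc3)(c4ccccc4)C(C)(C)C)C[C@H]6C(C)=C(C(=O)OC)[C@@]26N5CCCC5 | intermediate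
13 | lactone-fused aminocycloheptadiene ester (ring C6–C7–C8–C9=C10(CH3)–C1(CO2CH3)=C5(pyrrolidin-1-yl)) | O=C1O[C@@H]2[C@H]([C@@H]1CO[Si](c3ccccc3)(c4ccccc4)C(C)(C)C)CC=C(C)C(C(=O)OC)=C2N5CCCC5 | intermediate
14 | conjugated keto ester (C5=O, C1=C10, CO2CH3 on C1, CH3 on C10) | O=C1O[C@@H]2[C@H]([C@@H]1CO[Si](c3ccccc3)(c4ccccc4)C(C)(C)C)CCC(C)=C(C(=O)OC)C2=O | intermediate
15 | 5α-hydroxy enoate (C1=C10) | O=C1O[C@@H]2[C@H]([C@@H]1CO[Si](c3ccccc3)(c4ccccc4)C(C)(C)C)CCC(C)=C(C(=O)OC)[C@@H]2O | intermediate
16 | 1α,10α-epoxy-5α-hydroxy methyl ester (CO2CH3 on C1 and CH3 on C10 both β) | O=C1O[C@@H]2[C@H]([C@@H]1CO[Si](c3ccccc3)(c4ccccc4)C(C)(C)C)CC[C@]7(C)O[C@]7(C(=O)OC)[C@@H]2O | intermediate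
17 | 1α,5α-dihydroxy-9(10)-ene methyl ester (CO2CH3 β on C1) | O=C1O[C@@H]2[C@H]([C@@H]1CO[Si](c3ccccc3)(c4ccccc4)C(C)(C)C)CC=C(C)[C@@](O)(C(=O)OC)[C@@H]2O | intermediate
18 | 9β-boranyl triol (simplest form; not isolated) | O=C1O[C@@H]2[C@H]([C@@H]1CO[Si](c3ccccc3)(c4ccccc4)C(C)(C)C)C[C@@H](B)[C@H](C)[C@@](O)(CO)[C@@H]2O | intermediate
19 | tetraol: 1α,5α,9β-trihydroxy-1β-(hydroxymethyl)-10α-methyl lactone | O=C1O[C@@H]2[C@H]([C@@H]1CO[Si](c3ccccc3)(c4ccccc4)C(C)(C)C)C[C@@H](O)[C@H](C)[C@@](O)(CO)[C@@H]2O | intermediate
20 | 2,9-bis-O-TES ether of 19 | O=C1O[C@@H]2[C@H]([C@@H]1CO[Si](c3ccccc3)(c4ccccc4)C(C)(C)C)C[C@@H](O[Si](CC)(CC)CC)[C@H](C)[C@@](O)(CO[Si](CC)(CC)CC)[C@@H]2O | intermediate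
21 | 5-oxo-1α-hydroxy bis-TES ether | O=C1O[C@@H]2[C@H]([C@@H]1CO[Si](c3ccccc3)(c4ccccc4)C(C)(C)C)C[C@@H](O[Si](CC)(CC)CC)[C@H](C)[C@@](O)(CO[Si](CC)(CC)CC)C2=O | intermediate
22 | 1α,5β-dihydroxy bis-TES ether | O=C1O[C@@H]2[C@H]([C@@H]1CO[Si](c3ccccc3)(c4ccccc4)C(C)(C)C)C[C@@H](O[Si](CC)(CC)CC)[C@H](C)[C@@](O)(CO[Si](CC)(CC)CC)[C@H]2O | intermediate
23 | 3-methylbutanoic anhydride | CC(C)CC(=O)OC(=O)CC(C)C | starting material
24 | 5β-(3-methylbutanoyloxy)-1α-hydroxy bis-TES ether | O=C1O[C@@H]2[C@H]([C@@H]1CO[Si](c3ccccc3)(c4ccccc4)C(C)(C)C)C[C@@H](O[Si](CC)(CC)CC)[C@H](C)[C@@](O)(CO[Si](CC)(CC)CC)[C@H]2OC(=O)CC(C)C | intermediate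
25 | primary alcohol (24 without the C2 TES group; not isolated) | O=C1O[C@@H]2[C@H]([C@@H]1CO[Si](c3ccccc3)(c4ccccc4)C(C)(C)C)C[C@@H](O[Si](CC)(CC)CC)[C@H](C)[C@@](O)(CO)[C@H]2OC(=O)CC(C)C | intermediate
26 | 1β-carbaldehyde (C2 = CHO; 1α-OH, 9β-OTES, 5β-isovalerate) | O=C1O[C@@H]2[C@H]([C@@H]1CO[Si](c3ccccc3)(c4ccccc4)C(C)(C)C)C[C@@H](O[Si](CC)(CC)CC)[C@H](C)[C@@](O)(C=O)[C@H]2OC(=O)CC(C)C | intermediate
27 | (Z)-1-bromoprop-1-ene | C/C=C\Br | starting material
28 | (Z)-allylic alcohol: C1 carries CH(OH)–CH=CH–CH3 (Z), both C2 epimers | O=C1O[C@@H]2[C@H]([C@@H]1CO[Si](c3ccccc3)(c4ccccc4)C(C)(C)C)C[C@@H](O[Si](CC)(CC)CC)[C@H](C)[C@@](O)(C(O)/C=C\C)[C@H]2OC(=O)CC(C)C | intermediate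
29 | silylated Z-enone: C1 carries (Z)-but-2-enoyl; 9β-OTES, 13-OTBDPS | O=C1O[C@@H]2[C@H]([C@@H]1CO[Si](c3ccccc3)(c4ccccc4)C(C)(C)C)C[C@@H](O[Si](CC)(CC)CC)[C@H](C)[C@@](O)(C(=O)/C=C\C)[C@H]2OC(=O)CC(C)C | intermediate
30 | 9β,13-dihydroxy Z-enone (11-exo-hydroxymethyl lactone) | O=C1O[C@@H]2[C@H]([C@@H]1CO)C[C@@H](O)[C@H](C)[C@@](O)(C(=O)/C=C\C)[C@H]2OC(=O)CC(C)C | intermediate
31 | 13-O-methanesulfonate of 30 (not isolated) | O=C1O[C@@H]2[C@H]([C@@H]1COS(C)(=O)=O)C[C@@H](O)[C@H](C)[C@@](O)(C(=O)/C=C\C)[C@H]2OC(=O)CC(C)C | intermediate
32 | CNP0186412.2: 1α,9β-dihydroxy-10α-methyl-1β-[(Z)-but-2-enoyl]-5β-(3-methylbutanoyloxy)cycloheptane cis-fused at C6/C7 to the α-methylene γ-lactone | C=C1C(=O)O[C@@H]2[C@H]1C[C@@H](O)[C@H](C)[C@@](O)(C(=O)/C=C\C)[C@H]2OC(=O)CC(C)C | target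

Total step count: 21. Longest linear sequence: 21 steps (1 to 32; the route is fully linear).

Steps most likely to fail

Step 11. The cation released at C10 may lose a methyl proton instead of H-9, giving the exocyclic alkene, or a group on C1 may shift to C10 before any proton is lost. The fallback sets out from 16. MgBr2·OEt2 in ether opens the epoxide at the tertiary carbon with bromide capture and inversion, which forestalls any shift, to give the 10β-bromo-1α,5α-diol ester F3. DBU in toluene then removes HBr to give 17 together with its 10(14)-methylene isomer F4. RhCl3·3H2O in hot ethanol moves the exocyclic double bond into the ring by metal-hydride isomerisation; next to the quaternary C1 only the C9=C10 position is open. All material comes back to the route at 17.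

Step 12. Borane may add with poor facial selectivity if the β-carboxyl group on C1 hinders the β face more than the borate-bridged α face, and alkene hydroboration and ester reduction may not both run to completion in one operation. The fallback sets out from 17, separates the two events and puts the face under reagent control. Hydroboration with the enantiomer of monoisopinocampheylborane (IpcBH2) whose own preference is matched to β-attack, followed by H2O2/NaOAc, should give the 1α,5α,9β-trihydroxy-10α-methyl methyl ester F5. Its α-hydroxy ester is then reduced with BH3·THF and catalytic NaBH4, which comes back to the route at 19.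

Step 7. Conjugate addition to the β-methyl ynoate is slow, so thermal loss of the enamine or proton transfer within the zwitterion to an open-chain adduct may outrun cyclobutene formation. The fallback sets out from 8. Kinetic enolisation away from the acyloxy-bearing carbon (LiN(iPr)2, Me3SiCl, THF, −78 °C) gives the trimethylsilyl enol ether F1. TiCl4 in CH2Cl2 at −78 °C activates the ynoate for (2+2) addition, forming the same C9–C10 and C1–C5 bonds, to give the siloxycyclobutene F2. TBAF in wet THF then frees the cyclobutenolate, which cleaves the C5–C9 bond in a retro-aldol sense; acidic work-up gives the conjugated keto ester and comes back to the route at 14.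

Further compounds
F1 | step 7 | trimethylsilyl enol ether of 8 (OSiMe3 on C5, C5=C9) | O=C1O[C@@H]2[C@H]([C@@H]1CO[Si](c3ccccc3)(c4ccccc4)C(C)(C)C)CC=C2O[Si](C)(C)C
F2 | step 7 | siloxycyclobutene (analogue of 12 with OSiMe3 α on C5) | O=C1O[C@@H]2[C@H]([C@@H]1CO[Si](c3ccccc3)(c4ccccc4)C(C)(C)C)C[C@H]6C(C)=C(C(=O)OC)[C@@]26O[Si](C)(C)C
F3 | step 11 | 10β-bromo-1α,5α-diol methyl ester (CH3 α on C10) | O=C1O[C@@H]2[C@H]([C@@H]1CO[Si](c3ccccc3)(c4ccccc4)C(C)(C)C)CC[C@@](C)(Br)[C@@](O)(C(=O)OC)[C@@H]2O
F4 | step 11 | 10(14)-methylene isomer of 17 | O=C1O[C@@H]2[C@H]([C@@H]1CO[Si](c3ccccc3)(c4ccccc4)C(C)(C)C)CCC(=C)[C@@](O)(C(=O)OC)[C@@H]2O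
F5 | step 12 | 1α,5α,9β-trihydroxy-10α-methyl methyl ester | O=C1O[C@@H]2[C@H]([C@@H]1CO[Si](c3ccccc3)(c4ccccc4)C(C)(C)C)C[C@@H](O)[C@H](C)[C@@](O)(C(=O)OC)[C@@H]2O
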